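All runs are calculated on assumed constants; the scatter is artificial.

Two questions stand on each flask, larch and maple: which species holds most at the end, and how much.

| setting | south-west | south-east | south | larch | maple |
|---|---|---|---|---|---|
| substrate | 0.056 M | 0.13 M | 0.084 M | 0.084 M | 0.084 M |
| enzyme | 17 µM | 17 µM | 34 µM | 17 µM | 17 µM |
| remark | run made earlier | run made earlier | run made earlier |  |  |
| time |  |  |  | 12 min | 40 min |

| run | time / min | substrate / % | target / % | isomer of the product / % | uncatalysed product / % |
|---|---|---|---|---|---|
| south-west | 1.00 | 87.0 | 6.6 | 0 | 5.5 |
| south-west | 3.00 | 63.3 | 20.7 | 1.3 | 14.7 |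
| south-west | 6.00 | 32.9 | 37.7 | 5.5 | 22.8 |
| south-west | 8.00 | 16.7 | 47.5 | 9.8 | 26.0 |
| south-west | 12.0 | 0.2 | 53.5 | 19.2 | 26.9 |
| south-east | 1.00 | 91.3 | 3.3 | 0.3 | 6.1 |
| south-east | 2.00 | 82.8 | 6.1 | 0.5 | 10.9 |
| south-east | 3.00 | 75.0 | 9.1 | 1.3 | 16.1 |
| south-east | 6.00 | 54.0 | 16.7 | 2.6 | 27.2 |
| south-east | 12.0 | 21.8 | 28.7 | 8.5 | 40.4 |
| south | 2.50 | 63.8 | 22.5 | 1.6 | 12.0 |
| south | 5.00 | 31.8 | 43.2 | 5.4 | 19.3 |
| south | 8.00 | 3.1 | 61.9 | 12.5 | 21.8 |
| south | 10.0 | 0 | 59.1 | 19.3 | 21.8 |
| south | 12.0 | 0 | 54.4 | 23.5 | 21.8 |

(scatter of a reading: 0.3 percentage points)

* which of these there is most of at the end, counted by the substrate in it, larch (isomer of the product / substrate / uncatalysed product / target)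
* which of these there is most of at the end, counted by the substrate in it, maple (isomer of the product / substrate / uncatalysed product / target)
* the largest of these amounts at the end, in percent of the substrate charged, larch
* the largest of these amounts at the end, in percent of the substrate charged, maple



Two chemists read these runs differently. Both start from λ, the isomer gained per minute divided by the mean target over an interval. In the south-west run, between 3.00 min and 6.00 min, λ reads 0.0479 /min. That makes 0.575 for larch and 1.92 for maple of the turnover count N, the elapsed time multiplied by this early λ, which says how many times over the step has passed on the target's own amount.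

The first chemist holds that target drains one way into isomer at a fixed rate. The second holds that the step is reversible and relaxes towards an equilibrium, so λ must sink as isomer builds up. As evidence, the second cites the south run between 10.0 min and 12.0 min, where λ reads 0.0370 /min, less than the early reading. The first answers that the interval just before it, in the same south run, reads 0.0562 /min, more than the early reading, and that each reading carries a scatter of 0.3 percentage points. So the readings leave the dispute open, and maple, with the larger count, is where it can be tested. The thing to watch there is λ in the late readings.

The forecast is the first chemist's: target at 44% in larch, isomer of the product at 50% in maple, with the ground “Target then decays over 26 min to about 15%, so isomer ≈ 50%”. The second chemist accepts both species but puts maple's isomer below 50%.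

The flask gives target at 43.9% in larch and isomer of the product at 41.7% in maple, which is 8.3 points under the forecast.

    substrate + enzyme → target + enzyme, rate k1*[substrate]*[enzyme]/(1 + ([substrate]/Km1) + ([substrate]/Ksi1)^2) (1.70 mM, 0.0750 M, k = 2500 /M/s)
    substrate → uncatalysed product (k = 9.90 × 10⁻⁴ /s)
    target ⇌ isomer of the product (K = 2.40, k = 8.50 × 10⁻⁴ /s)

In maple, the forward half-life of target by the step to isomer is 14 min, but the slowest mode of the whole flask has a shorter half-life of 9.59 min, and at a count of 1.92 maple's target stands at 23.5%, against the 19.2% it shows at 400 min. Larch, at a count of 0.575, is the region left to the one-way view: its target stands at 43.9% against the forecast's 44%.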